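Slowness of the feed is where I began: by 20 h the dosing of birch has delivered 66.7% of its free monomer, while the larch feed, set to 20 h, has just ended.

| flask | free monomer | transfer agent | protic impurity | initiator | remark | time |
|---|---|---|---|---|---|---|
| south-west | 0.13 M (fed, over 20 h) | 3.9 mM | 0.065 M | 6.5 mM | run made earlier; the fed solution adds 0.10 times the starting volume |  |
| west | 0.13 M (fed, over 20 h) | 3.9 mM | 0.065 M | 9.8 mM | run made earlier; the fed solution adds 0.10 times the starting volume |  |
| north-east | 0.13 M (fed, over 20 h) | 1.9 mM | 0.065 M | 13 mM | run made earlier; the fed solution adds 0.10 times the starting volume |  |
| larch | 0.13 M (fed, over 20 h) | 3.90 mM | 0.0650 M | 13 mM | the fed solution adds 0.10 times the starting volume | 20 h |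
| birch | 0.13 M (fed, over 30 h) | 3.90 mM | 0.0650 M | 13 mM | the fed solution adds 0.10 times the starting volume | 20 h |

- which of the two ends with the longer chains by the average number of monomer units in a chain (chains begun, living or dead) ("neither" if they lie within 10%) (larch / birch / neither)
- average number of monomer units in a chain (chains begun, living or dead) at the end, larch
- average number of monomer units in a chain (chains begun, living or dead) at the end, birch

- every charge counts on the volume at the start, and the solution that is fed holds the whole dose
- the average divides the monomer in chains by the number of chains begun, living and dead together
- percentages count the whole charge, also what has not yet gone in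
- the earlier runs do not show the number of chains; that part of a forecast is a guess

The average asked for is the number-average degree of polymerization, so I needed a count of monomer and a count of chains. I kept one quantity: 10.0 is the dosed length of larch, the free monomer fed so far over the initiator charged, and birch has 6.67. That would be the chain length if the fed monomer went wholly into chains and each initiator charged began one chain, so I asked the earlier runs how far this holds.

- south-west (time / h: monomer in chains / %, free monomer / %): 4.00: 13.2, 5.4; 8.00: 31.8, 5.5; 12.0: 48.8, 6.3; 15.0: 62.0, 6.9; 20.0: 84.0, 8.4
- west (time / h: monomer in chains / %, free monomer / %): 4.00: 15.3, 4.0; 8.00: 34.6, 3.7; 12.0: 51.9, 4.1; 15.0: 66.4, 3.9; 20.0: 89.9, 4.5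
- north-east (time / h: monomer in chains / %, free monomer / %): 1.50: 4.8, 3.4; 3.00: 11.5, 3.1; 6.00: 25.3, 1.9; 10.0: 45.4, 2.7; 20.0: 93.6, 2.6

(scatter of a reading: 0.5 percentage points)

In the last row of each run the feed has just ended, so percent of charge is percent of fed: south-west holds 84.0% in chains, west 89.9%, north-east 93.6%. Down the free monomer column, south-west climbs from 5.4% to 8.4%, while north-east goes from 3.4% to 2.6%; transfer agent over initiator is 0.600 in south-west against 0.146 in north-east. So I took the transfer agent as ending chains rather than beginning them, which stays a guess, since no run shows chains. The larch ratio, 0.300, lies between that of west, 0.398, and that of north-east, so I took the middle of their shares, 91.8%, and used it for birch too. That gave me 9.18 for larch and 6.12 for birch, a factor of 1.50 apart, beyond the margin of 10%, so I chose larch.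

The forecast also chose larch, but with 7.5 for larch and 5 for birch, on the ground “Chains (guess): 13 mM initiator plus about 3 mM transfer, so about 16 mM in both.”

The flask gave larch, with 9.35 for larch and 6.40 for birch.

    living end + transfer agent → dead chain (kL = 28.2 M⁻¹ h⁻¹)
    protic impurity + free monomer → quenched substrate (k = 1.32 M⁻¹ h⁻¹)
    free monomer + initiator → living end + monomer in chains (k = 64.4 M⁻¹ h⁻¹)
    free monomer + living end → monomer in chains + living end, rate k4*[living end]*[free monomer] (k = 198 M⁻¹ h⁻¹)

In larch 92.6% of the charge stood in chains and 1.00% of the initiator was left, so the dosed length times that share, over the initiator spent, is 9.35. The neighbour of birch charged with 0.016 M of transfer agent kept the dosed length of 6.67 and ended with 50.3% of its charge in chains, 75.5% of what was fed, and 0.056% of its initiator left; the dosed length times that share is 5.03, and its average stood at 5.03.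

The earlier runs and the new flask stem from a simulated flask for substances that don't exist.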